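Everything rests on cutting the benzofuran at O1–C2 and at the bond from C3 to its carboxyl carbon. One divalent-palladium operation then closes the furan ring (O1, C2, C3, C3a, C7a), inserts CO at C3 and joins the acyl group to protected (R)-danshensu. It exploits the O1–C2(aryl)=C3–C(=O)O array, where C3 is squeezed between the 2-aryl ring and C4–H. The precursor is a fully benzylated 2-(arylethynyl)phenol that already carries the unhindered (E)-cinnamate of (R)-danshensu. Its phenol is kept as an acetate through the Sonogashira coupling and freed only one step before the cascade, since a free o-iodophenol would close to a 3-unsubstituted benzofuran under copper and amine.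

Key step: step 9

Remark on the chemistry: 3-(benzyloxy)-4-hydroxybenzaldehyde is taken as a catalogue compound. The constitution and configuration of the cascade precursor, the alcohol partner and the cascade product were checked atom by atom against the target and need no correction. Both stereocentres are (R) and come unchanged from (R)-danshensu. The 7-oxygen/5-propenoate pattern requires iodination at C5 of that aldehyde, ortho to the free phenol.

Step 1
Reactants: 1 sodium (R)-3-(3,4-dihydroxyphenyl)lactate (danshensu sodium)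
Product: 2 benzyl (2R)-3-[3,4-bis(benzyloxy)phenyl]-2-hydroxypropanoate
Conditions: BnBr (3.3 equiv), K2CO3 (2.5 equiv), DMF, rt, N2
Reagents that add atoms: benzyl bromide, BrCc1ccccc1
Why: Williamson O-alkylation under carbonate benzylates only the two phenoxides and the carboxylate, because K2CO3 does not deprotonate the aliphatic hydroxyl, and the stereocentre is not involved.

Step 2
Reactants: 2 benzyl (2R)-3-[3,4-bis(benzyloxy)phenyl]-2-hydroxypropanoate; 3 Meldrum's acid (2,2-dimethyl-1,3-dioxane-4,6-dione)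
Product: 4 3-{[(2R)-1-(benzyloxy)-3-[3,4-bis(benzyloxy)phenyl]-1-oxopropan-2-yl]oxy}-3-oxopropanoic acid (malonic half ester of 2)
Conditions: toluene, 100 °C
Reagents that add atoms: none
Why: Thermal alcoholysis of Meldrum's acid acylates the secondary alcohol at oxygen with loss of acetone, a standard entry to malonic half esters that leaves the C–O bond of the stereocentre, and so its (R) configuration, untouched.

Step 3
Reactants: 5 3-(benzyloxy)-4-hydroxybenzaldehyde
Product: 6 3-(benzyloxy)-4-hydroxy-5-iodobenzaldehyde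
Conditions: NIS (1.05 equiv), TFA (10 mol%), MeCN, 0 °C → rt
Reagents that add atoms: N-iodosuccinimide, O=C1CCC(=O)N1I
Why: Electrophilic aromatic iodination is directed by the free phenol to its only open ortho position (C5), the para position being occupied by the formyl group, exactly as in the iodination of vanillin.

Step 4
Reactants: 6 3-(benzyloxy)-4-hydroxy-5-iodobenzaldehyde; 4 malonic half ester of 2
Product: 8 benzyl (2R)-2-{[(2E)-3-[3-(benzyloxy)-4-hydroxy-5-iodophenyl]prop-2-enoyl]oxy}-3-[3,4-bis(benzyloxy)phenyl]propanoate, via arylidenemalonic half ester 7 (not isolated)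
Conditions: 4 (1.2 equiv), pyridine, piperidine (0.1 equiv), 55 °C
Reagents that add atoms: none
Why: Knoevenagel–Doebner condensation of a malonic half ester with a 4-hydroxybenzaldehyde (the ferulate and rosmarinate type) gives, after decarboxylation in pyridine, the thermodynamically preferred E-cinnamate directly as the danshensu ester, with no new stereocentre and no esterification step.

Step 5
Reactants: 8 benzyl (2R)-2-{[(2E)-3-[3-(benzyloxy)-4-hydroxy-5-iodophenyl]prop-2-enoyl]oxy}-3-[3,4-bis(benzyloxy)phenyl]propanoate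
Product: 9 benzyl (2R)-2-{[(2E)-3-[4-(acetyloxy)-3-(benzyloxy)-5-iodophenyl]prop-2-enoyl]oxy}-3-[3,4-bis(benzyloxy)phenyl]propanoate
Conditions: Ac2O (1.5 equiv), pyridine, DMAP (5 mol%), CH2Cl2, 0 °C → rt
Reagents that add atoms: acetic anhydride, CC(=O)OC(C)=O
Why: Routine O-acetylation of the acidic phenol masks the nucleophile that would otherwise add to the alkyne under the copper and amine conditions of the next coupling and give the 3-unsubstituted benzofuran.

Step 6
Reactants: 10 3,4-bis(benzyloxy)benzaldehyde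
Product: 11 1,2-bis(benzyloxy)-4-ethynylbenzene
Conditions: dimethyl (1-diazo-2-oxopropyl)phosphonate (1.3 equiv), K2CO3 (2 equiv), MeOH/THF, 0 °C → rt
Reagents that add atoms: dimethyl (1-diazo-2-oxopropyl)phosphonate (Ohira–Bestmann reagent), CC(=O)C(=[N+]=[N-])P(=O)(OC)OC
Why: Ohira–Bestmann (Seyferth–Gilbert) homologation converts a non-enolisable aryl aldehyde into the terminal alkyne under mild carbonate conditions that benzyl ethers tolerate.

Step 7
Reactants: 9 benzyl (2R)-2-{[(2E)-3-[4-(acetyloxy)-3-(benzyloxy)-5-iodophenyl]prop-2-enoyl]oxy}-3-[3,4-bis(benzyloxy)phenyl]propanoate; 11 1,2-bis(benzyloxy)-4-ethynylbenzene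
Product: 12 benzyl (2R)-2-{[(2E)-3-(4-(acetyloxy)-3-(benzyloxy)-5-{[3,4-bis(benzyloxy)phenyl]ethynyl}phenyl)prop-2-enoyl]oxy}-3-[3,4-bis(benzyloxy)phenyl]propanoate
Conditions: 11 (1.2 equiv), PdCl2(PPh3)2 (3 mol%), CuI (5 mol%), Et3N (3 equiv), THF, degassed, rt
Reagents that add atoms: none
Why: Sonogashira coupling of an electron-poor aryl iodide proceeds at room temperature, where the aryl acetate is stable to triethylamine and the trisubstituted cinnamate does not compete in a Heck reaction, so the alkyne is installed without ring closure.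

Step 8
Reactants: 12 benzyl (2R)-2-{[(2E)-3-(4-(acetyloxy)-3-(benzyloxy)-5-{[3,4-bis(benzyloxy)phenyl]ethynyl}phenyl)prop-2-enoyl]oxy}-3-[3,4-bis(benzyloxy)phenyl]propanoate
Product: 13 benzyl (2R)-2-{[(2E)-3-(3-(benzyloxy)-5-{[3,4-bis(benzyloxy)phenyl]ethynyl}-4-hydroxyphenyl)prop-2-enoyl]oxy}-3-[3,4-bis(benzyloxy)phenyl]propanoate
Conditions: pyrrolidine (2 equiv), CH2Cl2, 0 °C; dilute aqueous citric acid wash
Reagents that add atoms: none
Why: Chemoselective aminolysis of an aryl acetate works because the phenoxide is a far better leaving group than the alkoxides of the cinnamate and benzyl esters, and without copper, palladium or strong base the freed o-alkynylphenol should not cyclise.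

Step 9
Reactants: 13 benzyl (2R)-2-{[(2E)-3-(3-(benzyloxy)-5-{[3,4-bis(benzyloxy)phenyl]ethynyl}-4-hydroxyphenyl)prop-2-enoyl]oxy}-3-[3,4-bis(benzyloxy)phenyl]propanoate; 2 benzyl (2R)-3-[3,4-bis(benzyloxy)phenyl]-2-hydroxypropanoate
Product: 14 (2R)-1-(benzyloxy)-3-[3,4-bis(benzyloxy)phenyl]-1-oxopropan-2-yl 7-(benzyloxy)-2-[3,4-bis(benzyloxy)phenyl]-5-[(1E)-3-{[(2R)-1-(benzyloxy)-3-[3,4-bis(benzyloxy)phenyl]-1-oxopropan-2-yl]oxy}-3-oxoprop-1-en-1-yl]-1-benzofuran-3-carboxylate (nonabenzyl schizotenuin A)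
Conditions: Pd(O2CCF3)2 (10 mol%), p-benzoquinone (2 equiv), CO (1 atm), 2 (2 equiv), 4 Å MS, CH2Cl2, 0 °C → rt, 13 added over 4 h
Reagents that add atoms: carbon monoxide, [C-]#[O+]
Why: Electrophilic divalent palladium coordinates the alkyne of 13, the phenol oxygen adds anti to the aryl-bearing alkyne carbon, the resulting 3-benzofuranylpalladium inserts CO, the acylpalladium is intercepted by alcohol 2, and the zerovalent palladium released is returned to the divalent state by p-benzoquinone. The closest known reaction is the cyclisation–methoxycarbonylation of 2-alkynylphenols to benzofuran-3-carboxylates run in methanol; using a secondary α-hydroxy ester in twofold excess in a non-protic solvent is the one real extrapolation of the route. The furan ring (O1, C2, C3, C3a, C7a) closes in a 5-endo-dig mode that is fixed by the ortho relation of hydroxyl and alkyne, so no regiochemical choice arises. No stereocentre is formed, and the two (R) centres are either acylated at oxygen or left alone, so both are retained. The selectivity needed is CO insertion and alcohol capture over protodepalladation (3-H benzofuran) and over a second oxypalladation at the acylpalladium (diaryl ketone); a CO-saturated dry non-protic medium, ligand-free Pd(O2CCF3)2, excess 2 and slow addition of 13 are chosen to secure it. Because the ester carbonyl is delivered as CO and the alcohol meets a reactive acylpalladium, the crowded C3 ester needs no activation of a hindered 2-arylbenzofuran-3-carboxylic acid.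

Step 10
Reactants: 14 nonabenzyl schizotenuin A
Product: 15 schizotenuin A, (2R)-2-{[(2E)-3-(3-{[(1R)-1-carboxy-2-(3,4-dihydroxyphenyl)ethoxy]carbonyl}-2-(3,4-dihydroxyphenyl)-7-hydroxy-1-benzofuran-5-yl)prop-2-enoyl]oxy}-3-(3,4-dihydroxyphenyl)propanoic acid
Conditions: BCl3 (1 M in CH2Cl2, 27 equiv), pentamethylbenzene (30 equiv), CH2Cl2, −78 → 0 °C; MeOH then H2O quench; reversed-phase purification
Reagents that add atoms: none
Why: Lewis-acid debenzylation with a non-basic cation scavenger transfers each benzyl group of the seven aryl ethers and two benzyl esters to pentamethylbenzene, while the cinnamate alkene (which rules out hydrogenolysis), the benzofuran, the two secondary esters and both stereocentres are not touched by these non-reductive, base-free conditions.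

Compound list
1 | sodium (R)-3-(3,4-dihydroxyphenyl)lactate (danshensu sodium) | O[C@H](Cc1ccc(O)c(O)c1)C(=O)[O-].[Na+] | starting material
2 | benzyl (2R)-3-[3,4-bis(benzyloxy)phenyl]-2-hydroxypropanoate | O[C@H](Cc1ccc(OCc9ccccc9)c(OCc9ccccc9)c1)C(=O)OCc9ccccc9 | intermediate
3 | Meldrum's acid (2,2-dimethyl-1,3-dioxane-4,6-dione) | CC1(C)OC(=O)CC(=O)O1 | starting material
4 | 3-{[(2R)-1-(benzyloxy)-3-[3,4-bis(benzyloxy)phenyl]-1-oxopropan-2-yl]oxy}-3-oxopropanoic acid | OC(=O)CC(=O)O[C@H](Cc1ccc(OCc9ccccc9)c(OCc9ccccc9)c1)C(=O)OCc9ccccc9 | intermediate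
5 | 3-(benzyloxy)-4-hydroxybenzaldehyde | O=Cc1ccc(O)c(OCc9ccccc9)c1 | starting material
6 | 3-(benzyloxy)-4-hydroxy-5-iodobenzaldehyde | O=Cc1cc(I)c(O)c(OCc9ccccc9)c1 | intermediate
7 | 2-{[3-(benzyloxy)-4-hydroxy-5-iodophenyl]methylidene}-3-{[(2R)-1-(benzyloxy)-3-[3,4-bis(benzyloxy)phenyl]-1-oxopropan-2-yl]oxy}-3-oxopropanoic acid (arylidenemalonic half ester; either alkene isomer decarboxylates to the E product) | OC(=O)C(=Cc1cc(I)c(O)c(OCc9ccccc9)c1)C(=O)O[C@H](Cc1ccc(OCc9ccccc9)c(OCc9ccccc9)c1)C(=O)OCc9ccccc9 | intermediate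
8 | benzyl (2R)-2-{[(2E)-3-[3-(benzyloxy)-4-hydroxy-5-iodophenyl]prop-2-enoyl]oxy}-3-[3,4-bis(benzyloxy)phenyl]propanoate | O=C(/C=C/c1cc(I)c(O)c(OCc9ccccc9)c1)O[C@H](Cc1ccc(OCc9ccccc9)c(OCc9ccccc9)c1)C(=O)OCc9ccccc9 | intermediate
9 | benzyl (2R)-2-{[(2E)-3-[4-(acetyloxy)-3-(benzyloxy)-5-iodophenyl]prop-2-enoyl]oxy}-3-[3,4-bis(benzyloxy)phenyl]propanoate | O=C(/C=C/c1cc(I)c(OC(C)=O)c(OCc9ccccc9)c1)O[C@H](Cc1ccc(OCc9ccccc9)c(OCc9ccccc9)c1)C(=O)OCc9ccccc9 | intermediate
10 | 3,4-bis(benzyloxy)benzaldehyde | O=Cc1ccc(OCc9ccccc9)c(OCc9ccccc9)c1 | starting material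
11 | 1,2-bis(benzyloxy)-4-ethynylbenzene | C#Cc1ccc(OCc9ccccc9)c(OCc9ccccc9)c1 | intermediate
12 | benzyl (2R)-2-{[(2E)-3-(4-(acetyloxy)-3-(benzyloxy)-5-{[3,4-bis(benzyloxy)phenyl]ethynyl}phenyl)prop-2-enoyl]oxy}-3-[3,4-bis(benzyloxy)phenyl]propanoate | O=C(/C=C/c1cc(OCc9ccccc9)c(OC(C)=O)c(C#Cc2ccc(OCc9ccccc9)c(OCc9ccccc9)c2)c1)O[C@H](Cc1ccc(OCc9ccccc9)c(OCc9ccccc9)c1)C(=O)OCc9ccccc9 | intermediate
13 | benzyl (2R)-2-{[(2E)-3-(3-(benzyloxy)-5-{[3,4-bis(benzyloxy)phenyl]ethynyl}-4-hydroxyphenyl)prop-2-enoyl]oxy}-3-[3,4-bis(benzyloxy)phenyl]propanoate | O=C(/C=C/c1cc(OCc9ccccc9)c(O)c(C#Cc2ccc(OCc9ccccc9)c(OCc9ccccc9)c2)c1)O[C@H](Cc1ccc(OCc9ccccc9)c(OCc9ccccc9)c1)C(=O)OCc9ccccc9 | intermediate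
14 | nonabenzyl schizotenuin A: (2R)-1-(benzyloxy)-3-[3,4-bis(benzyloxy)phenyl]-1-oxopropan-2-yl 7-(benzyloxy)-2-[3,4-bis(benzyloxy)phenyl]-5-[(1E)-3-{[(2R)-1-(benzyloxy)-3-[3,4-bis(benzyloxy)phenyl]-1-oxopropan-2-yl]oxy}-3-oxoprop-1-en-1-yl]-1-benzofuran-3-carboxylate | O=C(/C=C/c1cc(OCc9ccccc9)c2oc(-c3ccc(OCc9ccccc9)c(OCc9ccccc9)c3)c(C(=O)O[C@H](Cc3ccc(OCc9ccccc9)c(OCc9ccccc9)c3)C(=O)OCc9ccccc9)c2c1)O[C@H](Cc1ccc(OCc9ccccc9)c(OCc9ccccc9)c1)C(=O)OCc9ccccc9 | intermediate
15 | schizotenuin A: (2R)-2-{[(2E)-3-(3-{[(1R)-1-carboxy-2-(3,4-dihydroxyphenyl)ethoxy]carbonyl}-2-(3,4-dihydroxyphenyl)-7-hydroxy-1-benzofuran-5-yl)prop-2-enoyl]oxy}-3-(3,4-dihydroxyphenyl)propanoic acid | O=C(/C=C/c1cc(O)c2oc(-c3ccc(O)c(O)c3)c(C(=O)O[C@H](Cc3ccc(O)c(O)c3)C(=O)O)c2c1)O[C@H](Cc1ccc(O)c(O)c1)C(=O)O | target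

Total step count: 10. Longest linear sequence: 8 steps (steps 1, 2, 4, 5, 7, 8, 9, 10, from 1 to 15).

Steps most likely to fail

Step 9. The alcohol is present only in small excess, so capture of the acylpalladium may be slow. Protodepalladation of the 3-benzofuranylpalladium before CO insertion, a second oxypalladation at the acylpalladium, or acyl transfer to the hydroquinone that accumulates could then take over. A higher CO pressure would be tried first. The fallback separates ring closure from carbonylation and uses only known chemistry. It sets out from 13 and returns at 14. Iodocyclisation of 13 (I2, NaHCO3, MeCN, rt; the same 5-endo-dig anti addition with iodonium as the electrophile) should give benzyl (2R)-2-{[(2E)-3-{7-(benzyloxy)-2-[3,4-bis(benzyloxy)phenyl]-3-iodo-1-benzofuran-5-yl}prop-2-enoyl]oxy}-3-[3,4-bis(benzyloxy)phenyl]propanoate F1. Alkoxycarbonylation of this heteroaryl iodide with 2 under zerovalent-palladium catalysis (Pd(OAc)2, Xantphos, Et3N, CO 1 atm, 2 in twofold excess, toluene, 80 °C) should then deliver 14.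

Step 10. Nine benzyl groups must leave in one operation. The two benzyl esters ionise more slowly than the aryl ethers, so cleavage may stop short, and warming to force it invites Friedel–Crafts re-benzylation of the electron-rich rings or loss of the secondary esters. The fallback stages the deprotection by two different mechanisms. It sets out from 14 and returns at 15. Triethylsilane transfer hydrogenolysis (Pd(OAc)2 cat., Et3SiH, Et3N, CH2Cl2, rt, aqueous work-up of the silyl esters) is selective for benzyl esters over aryl benzyl ethers and alkenes and should give the heptabenzyl ether diacid (2R)-2-{[(2E)-3-(7-(benzyloxy)-2-[3,4-bis(benzyloxy)phenyl]-3-{[(1R)-2-[3,4-bis(benzyloxy)phenyl]-1-carboxyethoxy]carbonyl}-1-benzofuran-5-yl)prop-2-enoyl]oxy}-3-[3,4-bis(benzyloxy)phenyl]propanoic acid F2. The seven aryl benzyl ethers, the easy substrates for BCl3 and pentamethylbenzene at −78 °C, would then be cleaved to 15.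

Step 4. The aldehyde is deactivated as its phenoxide in pyridine, so condensation may be slow. Prolonged heating in amine base risks erosion of configuration at the α-acyloxy ester carbon, premature decarboxylation of the half ester and aminolysis by piperidine. The fallback replaces the condensation by a Horner–Wadsworth–Emmons olefination under weak base. It sets out from 2 and 6 and returns at 9, so step 5 is bypassed. Alcohol 2 would be esterified with (diethoxyphosphoryl)acetic acid (EDC·HCl, DMAP cat., CH2Cl2, rt) to give benzyl (2R)-3-[3,4-bis(benzyloxy)phenyl]-2-{[(diethoxyphosphoryl)acetyl]oxy}propanoate F3. Aldehyde 6 would be acetylated (Ac2O, pyridine, rt) to 2-(benzyloxy)-4-formyl-6-iodophenyl acetate F4. Masamune–Roush olefination of F4 with F3 (LiCl, i-Pr2NEt, MeCN, rt) should give the E-cinnamate 9 directly.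

Further compounds
F1 | step 9 | benzyl (2R)-2-{[(2E)-3-{7-(benzyloxy)-2-[3,4-bis(benzyloxy)phenyl]-3-iodo-1-benzofuran-5-yl}prop-2-enoyl]oxy}-3-[3,4-bis(benzyloxy)phenyl]propanoate | O=C(/C=C/c1cc(OCc9ccccc9)c2oc(-c3ccc(OCc9ccccc9)c(OCc9ccccc9)c3)c(I)c2c1)O[C@H](Cc1ccc(OCc9ccccc9)c(OCc9ccccc9)c1)C(=O)OCc9ccccc9
F2 | step 10 | (2R)-2-{[(2E)-3-(7-(benzyloxy)-2-[3,4-bis(benzyloxy)phenyl]-3-{[(1R)-2-[3,4-bis(benzyloxy)phenyl]-1-carboxyethoxy]carbonyl}-1-benzofuran-5-yl)prop-2-enoyl]oxy}-3-[3,4-bis(benzyloxy)phenyl]propanoic acid | O=C(/C=C/c1cc(OCc9ccccc9)c2oc(-c3ccc(OCc9ccccc9)c(OCc9ccccc9)c3)c(C(=O)O[C@H](Cc3ccc(OCc9ccccc9)c(OCc9ccccc9)c3)C(=O)O)c2c1)O[C@H](Cc1ccc(OCc9ccccc9)c(OCc9ccccc9)c1)C(=O)O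
F3 | step 4 | benzyl (2R)-3-[3,4-bis(benzyloxy)phenyl]-2-{[(diethoxyphosphoryl)acetyl]oxy}propanoate | CCOP(=O)(OCC)CC(=O)O[C@H](Cc1ccc(OCc9ccccc9)c(OCc9ccccc9)c1)C(=O)OCc9ccccc9
F4 | step 4 | 2-(benzyloxy)-4-formyl-6-iodophenyl acetate | O=Cc1cc(I)c(OC(C)=O)c(OCc9ccccc9)c1
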